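The ratio I work with is substrate left over substrate charged, and I take its logarithm rather than counting target made.

| flask | substrate | reagent in the second phase | remark | time | volume of the second phase over the first |
|---|---|---|---|---|---|
| eta | 13 mM | 2 equiv | run made earlier |  |  |
| zeta | 30 mM | 2 equiv | run made earlier |  |  |
| flask | 20 mM | 2.00 equiv |  | 12 min | 0.50 |

| run | time / min | target / % | substrate / % |
|---|---|---|---|
| eta | 1.00 | 0 | 98 |
| eta | 2.00 | 2 | 96 |
| eta | 5.00 | 7 | 90 |
| eta | 12.0 | 15 | 76 |
| zeta | 3.00 | 7 | 93 |
| zeta | 6.00 | 14 | 85 |
| zeta | 10.0 | 18 | 77 |
| zeta | 12.0 | 20 | 70 |

(readings scatter by 1.5 percentage points)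

- in the second phase: reagent in the second phase; everything else is in the first
- charges count per volume of the first phase; a concentration in a rate is the amount of a species over the volume of its own phase; every rate counts per litre of the first phase
- the analysis behind the earlier runs scatters by 1.5 percentage points, standard deviation
- the earlier runs hold the two phases in the same ratio of volumes as the flask asked about

- amount of target at 12 min, in percent of the substrate charged
- part of the substrate charged that has reacted at 12 min

At 12.0 min the eta run keeps 76% of its substrate and the zeta run 70%, so ln(charged/left) per minute reads 0.0229 min⁻¹ and 0.0297 min⁻¹. The flask's c(substrate) of 20 mM lies close to the geometric mean of the two charges, 19.7 mM, so I take the mean of the two readings, 0.0263 min⁻¹, as the flask's loss constant, the logarithm of charged over left gained per minute, a pseudo-first-order constant as read.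

Now the ladder, quickest rung first. In the eta run target reads 2% at 2.00 min, against a scatter of 1.5 percentage points. Next comes the asked time, 12 min. Slowest is the half-life I reckon for the flask's substrate, ln(2)/k = 26.4 min, longer than the asked time. So I reckon 72.9% left and 27.1% reacted. At 12.0 min the two runs read, on mean, 64.6% of the reacted substrate as target, and carrying that share over to the flask gives me 17.5% of target.

The forecast gives 17.5% of target (15.5% to 19.8%) and 26.5% reacted (23.5% to 29.5%), calling it “an interpolation”. My conversion stands slightly above its figure.

The flask gives 17.9% of target and 27.3% reacted, inside both ranges.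

    reagent in the reaction phase ⇌ reagent in the second phase, rate k1*([reagent in the reaction phase] - [reagent in the second phase]/K1) per volume of the first phase (partition coefficient = 6.60, kL = 0.00130 s⁻¹)
    reagent in the reaction phase + target → over-reacted product (k = 1.00 L mol⁻¹ s⁻¹)
    2 reagent in the reaction phase → homo dimer (k = 0.160 L mol⁻¹ s⁻¹)
    substrate + reagent in the reaction phase → target (k = 0.370 L mol⁻¹ s⁻¹)

In the flask c(reagent in the reaction phase) stands at 1.38 mM at 6.00 min and 1.19 mM at 12.0 min, and 73% of the substrate is left against my 72.9%. For the same flask read at 20 min, k gives 59.1% left. The computed flask holds 59.7% of its substrate, with 40.3% reacted.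

(The data come from a simulation on assumed constants, noise included.)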